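**Assumption:** the SMILES encodes the castalagin/vescalagin skeleton: C1-aryl open-chain glucose with a 4,6-HHDP and a 2,3,5-NHTP, C1 as (1R). The three biaryl axes are not specified in the SMILES, so they are taken as the natural ones, set by the glucose tether.

## Retrosynthetic overview
1. Target (12) ⇒ global hydrogenolysis of the ten benzyl ethers of **11**.
2. **11** ⇒ tether-controlled intramolecular Cu/O2 oxidative ortho-couplings of the five galloyl phenols of **10**, closing the 4,6-HHDP and 2,3,5-NHTP macrocycles. The axial chirality is set by the glucose tether.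
3. **10** ⇒ intramolecular Friedel–Crafts hydroxyalkylation of the 2-O-aroyl ring onto the C1 aldehyde of **9**. This forms the C-aryl bond and the isochromanone (lactone) ring and sets C1.
4. **9** ⇒ MOM removal from **8** ⇒ hydrolysis of dithioacetal **7** ⇒ penta-aroylation of D-glucose diethyl dithioacetal **2** with acid **6**, which is made from methyl gallate.
5. Ring order: isochromanone ring first, then the three biaryl axes (HHDP and NHTP macrocycles) in one operation.

## Route

**Step 1**
Reactants: **1** D-glucose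
Product: **2** D-glucose diethyl dithioacetal
Conditions: EtSH (2.2 equiv), conc. HCl, 0 °C → rt
Reagents that add atoms: ethanethiol, CCS
Why: Fischer dithioacetalization locks glucose in its acyclic form with all five OH free, and C2–C5 keep the D-gluco configuration from the chiral pool.

**Step 2**
Reactants: **3** methyl gallate
Product: **4** methyl 3-hydroxy-4,5-bis(benzyloxy)benzoate
Conditions: BnBr (2.1 equiv), K2CO3, DMF, 0 °C → rt
Reagents that add atoms: benzyl bromide, BrCc1ccccc1
Why: Williamson etherification benzylates the most acidic 4-OH first and then one of the two equivalent flanking OH groups, so chromatography gives a single 3,4-dibenzyl isomer (a statistical reaction with some tribenzyl by-product).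

**Step 3**
Reactants: **4**
Product: **5** methyl 3-(methoxymethoxy)-4,5-bis(benzyloxy)benzoate
Conditions: MOMCl (1.5 equiv), i-Pr2NEt, CH2Cl2, 0 °C
Reagents that add atoms: chloromethyl methyl ether, ClCOC
Why: the remaining phenol is masked as an acid-labile MOM ether so that it survives esterification and can be unmasked selectively later.

**Step 4**
Reactants: **5**
Product: **6** 3-(methoxymethoxy)-4,5-bis(benzyloxy)benzoic acid
Conditions: LiOH, THF/MeOH/H2O, rt
Reagents that add atoms: none (hydrolysis adds only hydrogen to the product)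
Why: saponification of the methyl ester leaves the benzyl and MOM ethers intact.

**Step 5**
Reactants: **2** D-glucose diethyl dithioacetal and **6** acid
Product: **7** 2,3,4,5,6-penta-O-[3-(methoxymethoxy)-4,5-bis(benzyloxy)benzoyl]-D-glucose diethyl dithioacetal
Conditions: **6** (6.0 equiv, five aroyl groups transferred), EDC·HCl (6.5 equiv), DMAP (2 equiv), CH2Cl2, 35 °C
Reagents that add atoms: acid **6** (excess, supplies the five aroyl groups), 3-(methoxymethoxy)-4,5-bis(benzyloxy)benzoic acid, OC(=O)c1cc(OCOC)c(OCc2ccccc2)c(OCc2ccccc2)c1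
Why: Steglich esterification acylates all five sugar OH groups, and the carbinol stereocentres are untouched because there is no epimerizable carbonyl at this stage.

**Step 6**
Reactants: **7**
Product: **8** 2,3,4,5,6-penta-O-[3-(methoxymethoxy)-4,5-bis(benzyloxy)benzoyl]-aldehydo-D-glucose
Conditions: MeI (excess), CaCO3, MeCN/H2O, 60 °C
Reagents that add atoms: water, O
Why: S-methylation of the dithioacetal followed by hydrolysis releases the C1 aldehyde, and CaCO3 buffers the HI formed so the esters, benzyl ethers and MOM ethers survive (Fetizon-type dithioacetal cleavage).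

**Step 7**
Reactants: **8**
Product: **9** 2,3,4,5,6-penta-O-[3-hydroxy-4,5-bis(benzyloxy)benzoyl]-aldehydo-D-glucose
Conditions: TFA/CH2Cl2 (1:4), thioanisole (5 equiv), 0 °C → rt
Reagents that add atoms: none
Why: acidolysis of the five aryl MOM ethers, with thioanisole trapping the MOM cation, frees the phenols needed for the later cyclization and couplings, while benzyl ethers and esters survive dilute TFA at low temperature.

**Step 8**
Reactants: **9**
Product: **10** 4-hydroxy-3-substituted-3,4-dihydroisocoumarin (1R), i.e. the C-aryl lactone in which the O2-aroyl ring is bonded to C1, with 3,4,5,6-tetra-O-[3-hydroxy-4,5-bis(benzyloxy)benzoyl] groups on the remaining glucitol carbons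
Conditions: Sc(OTf)3 (10 mol %), MeNO2, 25 °C
Reagents that add atoms: none
Why: in an intramolecular Friedel–Crafts hydroxyalkylation the ring carbon para to the free OH attacks the Sc(III)-activated C1 aldehyde. Only the O2-aroyl ring can close a six-membered ring, and C1 is set by 1,2-induction from the existing C2 centre in the chair-like cyclic transition state, under reversible conditions that favour the more stable lactone diastereomer.

**Step 9 (key step)**
Reactants: **10**
Product: **11** decabenzyl 4,6-HHDP/2,3,5-NHTP C-glycosidic ellagitannin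
Conditions: Cu(OH)Cl·TMEDA (6 equiv), O2 (1 atm), CH2Cl2/MeOH (4:1), 2 mM, rt
Reagents that add atoms: none
Why: Cu(II)/amine oxidative phenol coupling joins carbons ortho to the free OH groups; the glucose tether pre-organizes the 4,6 (D–E), 3,5 (Q–P) and 2,3 (Q–R) pairs so they couple intramolecularly at high dilution, and it sets the three axial configurations, with no new central stereocentres.

**Step 10**
Reactants: **11**
Product: **12** target, castalagin/vescalagin (C1 = R) (CID 12302513)
Conditions: H2 (1 atm), Pd(OH)2/C, THF/MeOH, rt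
Reagents that add atoms: none (H2 adds only hydrogen)
Why: catalytic hydrogenolysis removes all ten benzyl ethers and leaves the aryl esters, the lactone and the benzylic C1–OH unchanged.

## Compound list
1 | D-glucose (aldehydo form) | C([C@H]([C@H]([C@@H]([C@H](C=O)O)O)O)O)O | starting material
2 | D-glucose diethyl dithioacetal | C([C@H]([C@H]([C@@H]([C@H](C(SCC)SCC)O)O)O)O)O | intermediate
3 | methyl gallate | COC(=O)c1cc(O)c(O)c(O)c1 | starting material
4 | methyl 3-hydroxy-4,5-bis(benzyloxy)benzoate | COC(=O)c1cc(O)c(OCc2ccccc2)c(OCc2ccccc2)c1 | intermediate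
5 | methyl 3-(methoxymethoxy)-4,5-bis(benzyloxy)benzoate | COC(=O)c1cc(OCOC)c(OCc2ccccc2)c(OCc2ccccc2)c1 | intermediate
6 | 3-(methoxymethoxy)-4,5-bis(benzyloxy)benzoic acid | OC(=O)c1cc(OCOC)c(OCc2ccccc2)c(OCc2ccccc2)c1 | intermediate
7 | penta-aroyl dithioacetal | C([C@H]([C@H]([C@@H]([C@H](C(SCC)SCC)OC(=O)c3cc(OCOC)c(OCc4ccccc4)c(OCc4ccccc4)c3)OC(=O)c3cc(OCOC)c(OCc4ccccc4)c(OCc4ccccc4)c3)OC(=O)c3cc(OCOC)c(OCc4ccccc4)c(OCc4ccccc4)c3)OC(=O)c3cc(OCOC)c(OCc4ccccc4)c(OCc4ccccc4)c3)OC(=O)c3cc(OCOC)c(OCc4ccccc4)c(OCc4ccccc4)c3 | intermediate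
8 | aldehydo penta-aroyl-glucose (MOM/Bn) | C([C@H]([C@H]([C@@H]([C@H](C=O)OC(=O)c3cc(OCOC)c(OCc4ccccc4)c(OCc4ccccc4)c3)OC(=O)c3cc(OCOC)c(OCc4ccccc4)c(OCc4ccccc4)c3)OC(=O)c3cc(OCOC)c(OCc4ccccc4)c(OCc4ccccc4)c3)OC(=O)c3cc(OCOC)c(OCc4ccccc4)c(OCc4ccccc4)c3)OC(=O)c3cc(OCOC)c(OCc4ccccc4)c(OCc4ccccc4)c3 | intermediate
9 | aldehydo penta-aroyl-glucose with free phenols | C([C@H]([C@H]([C@@H]([C@H](C=O)OC(=O)c3cc(O)c(OCc4ccccc4)c(OCc4ccccc4)c3)OC(=O)c3cc(O)c(OCc4ccccc4)c(OCc4ccccc4)c3)OC(=O)c3cc(O)c(OCc4ccccc4)c(OCc4ccccc4)c3)OC(=O)c3cc(O)c(OCc4ccccc4)c(OCc4ccccc4)c3)OC(=O)c3cc(O)c(OCc4ccccc4)c(OCc4ccccc4)c3 | intermediate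
10 | C-aryl lactone (1R) | C([C@H]([C@H]([C@@H]([C@H]3OC(=O)c4cc(O)c(OCc5ccccc5)c(OCc5ccccc5)c4[C@H]3O)OC(=O)c3cc(O)c(OCc4ccccc4)c(OCc4ccccc4)c3)OC(=O)c3cc(O)c(OCc4ccccc4)c(OCc4ccccc4)c3)OC(=O)c3cc(O)c(OCc4ccccc4)c(OCc4ccccc4)c3)OC(=O)c3cc(O)c(OCc4ccccc4)c(OCc4ccccc4)c3 | intermediate
11 | decabenzyl HHDP/NHTP polycycle | O=C1OC[C@H]2OC(=O)c3cc(OCc6ccccc6)c(OCc6ccccc6)c(O)c3-c3c(O)c(OCc6ccccc6)c(OCc6ccccc6)c4c3C(=O)O[C@H]([C@H]3OC(=O)c5c-4c(O)c(OCc6ccccc6)c(OCc6ccccc6)c5[C@H]3O)[C@@H]2OC(=O)c2cc(OCc6ccccc6)c(OCc6ccccc6)c(O)c2-c2c1cc(OCc6ccccc6)c(OCc6ccccc6)c2O | intermediate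
12 | target (CID 12302513) | O=C1OC[C@H]2OC(=O)c3cc(O)c(O)c(O)c3-c3c(O)c(O)c(O)c4c3C(=O)O[C@H]([C@H]3OC(=O)c5c-4c(O)c(O)c(O)c5[C@H]3O)[C@@H]2OC(=O)c2cc(O)c(O)c(O)c2-c2c1cc(O)c(O)c2O | target

**Total steps:** 10. **Longest linear sequence:** 9 steps (Steps 2 → 3 → 4 → 5 → 6 → 7 → 8 → 9 → 10).

## Three steps most likely to fail
1. **Step 9, triple oxidative coupling.** Mispairing (for example D–P), oligomerization or over-oxidation could occur, and the Q–R coupling is an ortho–para one.
   Fallback: make each axis stepwise from pre-halogenated partners. Ortho-iodinate acid **6** to give 2-iodo-galloyl esters for the D/E, Q/P and Q/R pairs, then close each macrocycle by intramolecular Ullmann coupling (Cu, DMF), with the glucose tether fixing each axis.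
2. **Step 8, hydroxyalkylation.** It may give the wrong C1 epimer, lose the benzylic OH by ionization, or attack the wrong ring.
   Fallback: use the gluconic acid oxidation level instead of the aldehyde. Convert penta-O-aroyl-D-gluconic acid to its acid chloride and close the isochromane-1,4-dione by intramolecular Friedel–Crafts acylation (SnCl4). Then reduce the C1 ketone with a bulky hydride (L-Selectride, −78 °C) from the less hindered face to set C1-OH.
3. **Step 6, aldehyde unmasking.** The α-acyloxy aldehyde **8** may epimerize at C2 or undergo β-elimination of the 3-O-aroyl group.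
   Fallback: never isolate the free aldehyde. Convert penta-O-aroyl-D-gluconic acid to its acid chloride and generate the aldehyde by Rosenmund reduction (H2, Pd/BaSO4), then cyclize it directly in the same pot with Sc(OTf)3.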